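58% is where product stands in the oak run at 20.0 min, with open intermediate down to 0%. This reckoning reads the missing 42.0% as open intermediate lost by a side exit, and it takes the product exit as a step that uses partner A. Product over loss, divided by the equivalents of partner A charged, gives 0.986, the product odds per equivalent of partner A, a selectivity factor read from a run with scatter.

| flask | starting material | partner A | partner B | remark | time |
|---|---|---|---|---|---|
| oak | 0.80 M | 1.4 equiv | 3 equiv | run made earlier |  |
| flask | 0.80 M | 0.900 equiv | 3.00 equiv |  | 1.0 h |

- oak (time / min: open intermediate / %, product / %): 1.33: 32, 8; 2.50: 34, 13; 5.00: 21, 33; 10.0: 8, 46; 20.0: 0, 58

(scatter of a reading: 1.5 percentage points)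



- when, up to 1.0 h, the flask holds most open intermediate, in min
- the amount of open intermediate, in percent of the starting material charged, at that time
- the first time at which open intermediate reaches 12%, in the same percent, in min

The new flask looks nearly the same as the oak run. Starting material and partner B stand as before, but partner A falls to 0.900 equiv from 1.4 equiv. The flask's odds are then 0.888, so it should end at 47.0% product, below the oak run's 58%. In this reckoning open intermediate leaves by both exits, and its clearing is taken to scale with one plus the odds. The flask is then reckoned to clear at 0.793 of the oak run's pace. With formation taken as unchanged, the oak run's peak reading of 34% is reckoned to become 42.9% in the flask.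

The forecast gives 25.5% at 2.2 min, with the level reached at 0.4 min, on the ground that “formation stops earlier”, and its peak lies below this reckoning's.

The flask peaks at 40.3% at 2.28 min and reaches the level at 0.231 min, so the reckoned peak stands 2.6 percentage points high. Changing partner A from the oak charge to the flask's carries the computed peak from 33.6% to 40.3%. The odds gave 47.0% product, and the flask ends at 46.4%.

    starting material + partner B → open intermediate (k = 0.00424 M⁻¹ s⁻¹)
    partner B + partner A → second intermediate (k = 0.0117 M⁻¹ s⁻¹)
    open intermediate + second intermediate → product (k = 0.00454 M⁻¹ s⁻¹)
    open intermediate → decomposed reagent (k = 0.00253 s⁻¹)

The neighbour with 1.80 equiv of partner B keeps the flask's partner A, and the odds, taken over although partner B differs, again assign 47.0% of the consumed starting material to product. With 13% of its starting material left, that reckoning gives 40.9%, and the neighbour computes to 39.7%.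

All runs are simulated on assumed constants.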